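A small charge of Q, 19.5 mM against 15 mM of L, stands beside 15.0 mM of X from the start, and X competes with Q for L.

| flask | L | Q | X | remark | time |
|---|---|---|---|---|---|
| red | 15 mM | 19.5 mM | 15 mM | run made earlier |  |
| violet | 15 mM | 27 mM | 15 mM | run made earlier |  |
| green | 15 mM | 43 mM | 15 mM | run made earlier |  |
| ochre | 15 mM | 19.5 mM | 30 mM | run made earlier |  |
| theta | 15 mM | 19.5 mM | 15.0 mM | a single well-mixed tank run continuously and read at steady state, 25 h in it on average |  |
| alpha | 15 mM (fed, over 20.0 h) | 19.5 mM | 15.0 mM | all but L at the start; L goes in evenly over 20.0 h, the run ends at 25 h | 25 h |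
| eta | 15 mM | 19.5 mM | 15.0 mM | everything together in a closed stirred flask, run for 25 h | 25 h |
| beta | 15 mM | 19.5 mM (fed, over 20.0 h) | 15.0 mM | all but Q at the start; Q goes in evenly over 20.0 h, the run ends at 25 h | 25 h |

| run | time / h | E / % | Z / % |
|---|---|---|---|
| red | 2.00 | 2.9 | 0.9 |
| red | 3.00 | 2.2 | 3.3 |
| red | 5.00 | 4.0 | 1.0 |
| red | 8.00 | 11.1 | 2.3 |
| red | 10.0 | 15.0 | 5.7 |
| red | 15.0 | 20.4 | 4.5 |
| red | 25.0 | 29.4 | 4.7 |
| violet | 1.50 | 0.4 | 1.2 |
| violet | 5.00 | 9.4 | 2.6 |
| violet | 8.00 | 15.3 | 4.6 |
| violet | 12.0 | 28.3 | 3.2 |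
| violet | 20.0 | 38.7 | 4.2 |
| violet | 25.0 | 45.1 | 5.8 |
| violet | 30.0 | 48.7 | 3.7 |
| green | 1.50 | 4.0 | 1.9 |
| green | 5.00 | 22.8 | 2.0 |
| green | 8.00 | 36.5 | 3.2 |
| green | 12.0 | 47.6 | 5.2 |
| green | 20.0 | 62.8 | 3.3 |
| green | 25.0 | 66.0 | 4.8 |
| green | 30.0 | 70.7 | 4.1 |
| ochre | 2.50 | 1.3 | 2.1 |
| ochre | 8.00 | 10.7 | 4.8 |
| ochre | 15.0 | 19.2 | 8.8 |
| ochre | 20.0 | 25.9 | 8.8 |
| ochre | 30.0 | 32.8 | 9.6 |

(scatter of a reading: 1 percentage point)

- a species is counted by the L in it: one J counts as two
- the stated concentrations are those of everything mixed, before any reaction; amounts are the same in each set-up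
- the analysis behind the earlier runs scatters by 1 percentage point, standard deviation
- steps under discussion: L + Q -> X + D; D + Q -> X + E; X + L -> Z; 2 L -> J
- the feed brings no volume worth counting
- the earlier runs were made in a closed, stirred flask

1. the set-up with the highest share of E in all that became E or Z, at the outlet or at the end ("none" if the first two lie within 2 percentage points) (theta / alpha / eta / beta / none)
2. share of E in all that became E or Z, at the outlet or at the end, theta
3. share of E in all that became E or Z, at the outlet or at the end, alpha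
4. share of E in all that became E or Z, at the outlet or at the end, eta
5. share of E in all that became E or Z, at the outlet or at the end, beta

I carry one quantity, the toll: Z made per L taken up by Q, Z/(D + E). Both steps are first order in c_L, so dividing one rate by the other removes c_L and time, and the toll follows c_X/c_Q times a selectivity factor, the ratio of the two rate constants.

While D stands, the share E/(E + Z) lies below its ceiling (D + E)/(D + E + Z). In green at 30.0 h, D + E is at least E and at most the L charged, so the toll there lies between 4.10% and 0.0580. I scale by the charged c_X/c_Q, taking its later rise to be alike in both flasks: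

low toll = 0.0904, high toll = 0.128

ceiling from the low toll = 91.7%

Red is eta's recipe, so its reading at 25.0 h, with E and Z each moved by one scatter in opposite directions, which keeps E + Z as read, tightens this:

from below 83.3%, from above 89.1%

The forecast names eta, with 76% for theta, 81% for alpha, 72% for beta and 86% for eta, “read directly”, which is inside my bracket.

The flask gives 76.1%, 80.6%, 70.4% and, for eta, 84.3%, the highest, so eta is best.

    L + Q → X + D (k = 0.00177 /M/s)
    D + Q → X + E (k = 0.00125 /M/s)
    X + L → Z (k = 1.22 × 10⁻⁴ /M/s)
    2 L → J (k = 0.00125 /M/s)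

In eta at 12.5 h, L stood at 15.8%, D at 29.0% and Z at 4.16%. By 25.0 h, D + Q had carried E from 17.3% to 29.7%, while Z reached 5.52% and D still held 23.3%. The toll then is 0.104, between my two.

For alpha's flask with 4.9 mM of Q, the low toll scaled by the charged c_X/c_Q gives 0.360, and so a ceiling near 73.5%; both are estimates, not bounds, since this flask is fed and the scaling took the rise of c_X/c_Q from closed flasks. Computed, its toll is 0.344, its ceiling 74.4% and its share 28.5%, with D at 14.9% beside E at 2.38%.

All runs come from a simulation with constants of no real substance; the scatter is artificial.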